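The readings are simulated on assumed constants, and the scatter is random.

Follow the reagent.

| flask | starting material | reagent | remark | time |
|---|---|---|---|---|
| blue | 0.80 M | 0.34 M | run made earlier |  |
| violet | 0.80 M | 1.5 M | run made earlier |  |
| dawn | 0.80 M | 0.400 M |  | 3.0 d |
| noon | 0.80 M | 2.40 M |  | 3.0 d |
| dusk | 0.80 M | 0.640 M |  | 3.0 d |

| run | time / h | bis adduct / % | first product / % | starting material / % |
|---|---|---|---|---|
| blue | 6.00 | 3.1 | 16.0 | 76.0 |
| blue | 12.0 | 4.9 | 19.0 | 70.4 |
| blue | 20.0 | 5.0 | 19.1 | 68.1 |
| blue | 25.0 | 4.9 | 19.3 | 67.6 |
| blue | 30.0 | 5.3 | 19.8 | 68.1 |
| blue | 40.0 | 5.4 | 19.5 | 67.9 |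
| violet | 3.00 | 13.5 | 21.8 | 46.1 |
| violet | 5.00 | 21.4 | 18.9 | 33.8 |
| violet | 8.00 | 28.4 | 15.1 | 22.9 |
| violet | 12.0 | 33.3 | 11.8 | 17.0 |
| violet | 20.0 | 38.5 | 8.1 | 11.4 |
| violet | 40.0 | 42.9 | 5.0 | 6.8 |

(each reading ± 0.3 percentage points)



- which of these holds the largest part of the starting material at the end of dawn (starting material / other mono adduct / bis adduct / first product)
- which of these holds the largest part of the starting material at the end of noon (starting material / other mono adduct / bis adduct / first product)
- which of these holds the largest part of the starting material at the end of dusk (starting material / other mono adduct / bis adduct / first product)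
- how much bis adduct is there at the end of noon, in percent of the starting material charged

Time is the first setting. By hand it should do nothing once the reagent charge is used, and the blue run's starting material reads 68.1 % at 20.0 h and 67.9 % at 40.0 h. Over the last four blue readings I average starting material 67.9 %, first product 19.4 % and bis adduct 5.15 %.

Reagent is the second setting. Each starting material lost took one reagent, and any further reagent taken is a second addition. I take blue's charge of 0.425 per starting material as used, so subtracting the 32.1 % lost leaves for second additions 10.4 % of the starting material charged. That gives 0.494 as the bis share, bis adduct per second addition. The remaining second additions sit in something unread, and the balance then leaves 2.23 % for other mono adduct. More reagent does raise bis adduct: at 40.0 h violet reads 42.9 % against blue's 5.4 %.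

Noon charges 3.00 per starting material, and taking each through two additions still leaves at least 0.800 M reagent. Violet's first reading gives a starting-material half-life of 2.69 h, which scales to 5.04 h at that floor, so 3.0 d is ample. I therefore count one second addition per starting material in noon, and I commit to bis adduct largest, at 49.4 %. For dawn and dusk, blue's 0.755 lost per reagent leaves starting material at 62.3 % and 39.6 %, and I name it largest in both.

The forecast names starting material for dawn and starting material for dusk, as I do. For noon it names other mono adduct, with 46 % bis adduct: “Other mono about 54%, bis about 46%, a close call.”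

Noon ends with bis adduct largest, at 51.6 %. Dawn and dusk end with starting material, at 63.5 % and 47.6 %.

    starting material + reagent → first product + by-product (k = 0.210 M⁻¹ h⁻¹)
    starting material + reagent → other mono adduct + by-product (k = 0.0160 M⁻¹ h⁻¹)
    reagent + first product → bis adduct + by-product (k = 0.240 M⁻¹ h⁻¹)
    reagent + other mono adduct → bis adduct + by-product (k = 0.0930 M⁻¹ h⁻¹)
    crystals ⇌ by-product, rate k5*(cs5 - [by-product]) while solid is left; crystals form when [by-product] > cs5 (solubility = 0.320 M, k = 15.0 h⁻¹)
    reagent + first product → over-reaction product (k = 0.260 M⁻¹ h⁻¹)

In noon the step to first product ran while starting material was there, with >99.9 % of its turnover behind it at 1.50 d. At 0.128 d first product was leaving both ways, with half-lives of 0.085 d to bis adduct and 0.078 d to over-reaction product. Noon's bis share ends at 0.517, against my 0.494. A neighbour of noon, charged with 1.4 M reagent, counts for second additions 82.1 % of the starting material charged, and 0.494 of those is 40.6 %; that neighbour flask holds 41.1 % bis adduct.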